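The earlier runs and the new flask stem from a simulated flask for substances that don't exist, and the scatter is random.

A catalyst cannot complete more turnovers than the reagent delivered to it allows, because each round of the proposed steps takes one reagent and gives one target, so I set turnovers delivered against turnovers made in the earlier runs.

| flask | substrate | reagent | free catalyst | temperature | remark | time |
|---|---|---|---|---|---|---|
| Sunday's | 0.40 M | 0.40 M (fed, over 25 min) | 20 mM | 110 °C | run made earlier |  |
| Thursday's | 0.40 M | 0.40 M (fed, over 25 min) | 80 mM | 132 °C | run made earlier |  |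
| green | 0.40 M | 0.400 M (fed, over 25 min) | 40 mM | 100 °C |  | 25 min |
| grey | 0.40 M | 0.400 M | 40 mM | 140 °C | everything together at the start | 25 min |

| run | time / min | target / % | substrate / % |
|---|---|---|---|
| Sunday's | 4.00 | 1.5 | 99.9 |
| Sunday's | 8.00 | 4.4 | 95.8 |
| Sunday's | 12.0 | 9.3 | 91.5 |
| Sunday's | 15.0 | 12.3 | 87.7 |
| Sunday's | 20.0 | 17.8 | 81.7 |
| Thursday's | 0.500 | 0 | 99.5 |
| Thursday's | 1.50 | 2.7 | 98.0 |
| Thursday's | 3.00 | 8.1 | 90.7 |
| Thursday's | 4.00 | 9.6 | 89.3 |
| Thursday's | 6.00 | 17.2 | 83.3 |

(standard deviation of a reading: 1 percentage point)

1. the winner by amount of target, in percent of the substrate charged; "neither" if no more than 2 percentage points parts them (green / grey / neither)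
2. how much target is there at the end, in percent of the substrate charged: green
3. how much target is there at the end, in percent of the substrate charged: grey

At the last reading of Sunday's run the feed had delivered 16.0 turnovers per catalyst and 3.56 had been made. Because delivery ran far ahead, I placed the rate-limiting step in the catalyst's round and not in the feed. So the slope of Sunday's rows from 8.00 min to 20.0 min gave me the quantity I carried, the turnover rate, meaning target made per catalyst per minute: 0.223 min⁻¹, as a reading, after a lag of about 4.06 min.

Thursday's last row read differently: 1.20 delivered and 0.860 made, a share of 0.717 as a reading, so I took that run to be following its feed and drew from it a share, not a catalyst rate.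

For green I assumed the turnover rate halves over the 10.0 K below Sunday's temperature, and I kept Sunday's lag, which gave 2.34 turnovers, or 23.4% target. For grey, the same rule gave 1.79 min⁻¹, so its 10.0 turnovers of reagent needed 5.60 min, less than the time allowed. I therefore counted grey by the share of its reagent turned into target, an estimate I put between my 23.4% for green and Thursday's 71.7%, and so I chose grey.

The forecast said grey, with 20% for green and 50% for grey, noting that “all the reagent is present at once”; my green figure stood higher.

The flasks gave 21.3% for green, which is 2.13 turnovers against my 2.34, and 43.7% for grey, which is 4.37 of the 10.0 charged, so the winner was grey.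

    2 reagent → self-condensation product (k = 0.290 L mol⁻¹ min⁻¹, Ea = 62.0 kJ mol⁻¹)
    catalyst intermediate D → free catalyst + target (k = 20.0 min⁻¹, Ea = 82.0 kJ mol⁻¹)
    reagent + free catalyst → catalyst intermediate A (k = 2.80 L mol⁻¹ min⁻¹, Ea = 83.0 kJ mol⁻¹)
    substrate + catalyst intermediate C → catalyst intermediate D (k = 29.0 L mol⁻¹ min⁻¹, Ea = 56.0 kJ mol⁻¹)
    catalyst intermediate A ⇌ by-product + catalyst intermediate B (K = 0.130 M, k = 6.10 min⁻¹, Ea = 87.0 kJ mol⁻¹, ΔH = −46.0 kJ mol⁻¹)
    2 catalyst intermediate A ⇌ resting dimer (K = 17.0 L mol⁻¹, k = 1.40 L mol⁻¹ min⁻¹, Ea = 84.0 kJ mol⁻¹, ΔH = −31.0 kJ mol⁻¹)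
    catalyst intermediate B → catalyst intermediate C (k = 0.280 min⁻¹, Ea = 100 kJ mol⁻¹)
    (constants at 100 °C)

The same reckoning went to a further flask, green repeated at 125 °C, with amounts and time held. The halving rule, run upward from Sunday, gave 0.632 min⁻¹, which over 25 min came to 15.8 turnovers, more than the 10.0 delivered. So I counted this flask by its feed, and Thursday's share, carried over as an estimate, gave 7.17 turnovers, or 71.7% target. This flask held 59.1% target, which is 5.91 turnovers.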